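Everything rests on building ring A instead of alkylating a phloroglucinol. The feature exploited is ring A itself (C4a–C8a): its three oxygens have different fates (O1 closes ring C, O5 and O7 stay hydroxyl) and C6 and C8 bear different chains (geranyl, prenyl). A Danheiser benzannulation of a 2-geranyl-3-(methoxymethoxy)cyclobutenone with a prenyl-bearing triisopropylsiloxyalkyne forges C8–C8a, C6–C7 and C4a–C8a in one operation and delivers a phenol in which O1 alone is unprotected, O5 is an acetal, O7 a silyl ether and each chain sits on a reagent-defined carbon. The C4a–H left over is lithiated and acylated to a chalcone; peptide-catalysed epoxidation and closure through O1 set C3 and C2.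

Key step: step 5

Remark: geranyl = (2E)-3,7-dimethylocta-2,6-dien-1-yl, prenyl = 3-methylbut-2-en-1-yl, MOM = methoxymethyl, THP = oxan-2-yl, TIPS = tri(propan-2-yl)silyl. The THP acetal carbon is not controlled, so 16, 22, 23, 24 and 25 are mixtures of two epimers at that carbon; it is removed in step 12. Diones 2 and 5 are drawn as the tautomer named.

Step 1
Reactants: 1 3-ethoxycyclobut-2-en-1-one
Product: 2 cyclobutane-1,3-dione
Conditions: 2 M aq. HCl, 0 °C → rt; used at once
Reagents that add atoms: water, O
Why: Acid-catalysed hydrolysis of a vinylogous ester (water adds at C3 and ethanol leaves) should release the parent dione, which is strongly acidic and is carried on without storage because it decomposes on standing.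

Step 2
Reactants: 2 cyclobutane-1,3-dione (1.5 equiv); 3 geranyl bromide
Product: 5 2-geranyl-3-hydroxycyclobut-2-en-1-one, via O-geranyl enol ether 4 (not isolated)
Conditions: K2CO3, DMF, 0 °C → rt; then Pd(PPh3)4 (5 mol %), 50 °C; acid–base extraction
Reagents that add atoms: none
Why: O-Alkylation of the very acidic enol gives allyl enol ether 4, which zerovalent palladium ionises to a geranyl–palladium cation and the diketonate that recombine at carbon through the unsubstituted allyl terminus (Tsuji–Trost allylation in its O-to-C allyl-transfer form), so that the chain ends up on C2 with its E alkene intact because syn–anti isomerisation would need a tertiary σ-allyl complex.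

Step 3
Reactants: 5 2-geranyl-3-hydroxycyclobut-2-en-1-one
Product: 6 2-geranyl-3-(methoxymethoxy)cyclobut-2-en-1-one
Conditions: MOMCl, i-Pr2NEt, CH2Cl2, 0 °C; chromatography on Et3N-treated silica
Reagents that add atoms: chloromethyl methyl ether, COCCl
Why: Deprotonation of the enol O–H gives the symmetric 2-geranyl diketonate, which the hard electrophile MOMCl alkylates on oxygen (enol ether formation) faster than proton transfer can move the double bond away from the geranyl-bearing carbon, and either oxygen gives the same 2-geranyl-3-alkoxy isomer.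

Step 4
Reactants: 7 ethyl 4-methylpent-3-enoate
Product: 10 triisopropyl[(5-methylhex-4-en-1-yn-1-yl)oxy]silane, via lithium dibromoenolate 8 (not isolated), via lithium ynolate 9 (not isolated)
Conditions: CH2Br2, lithium 2,2,6,6-tetramethylpiperidide, THF, −78 °C; LiN(SiMe3)2; n-BuLi, −78 °C → rt; i-Pr3SiCl, −78 → 0 °C
Reagents that add atoms: dibromomethane, BrCBr; chlorotri(propan-2-yl)silane, CC(C)[Si](Cl)(C(C)C)C(C)C
Why: Kowalski ester homologation: LiCHBr2 adds to the ester, the resulting dibromoketone is deprotonated to 8, bromine–lithium exchange triggers a 1,2-shift to ynolate 9, and the bulky silyl chloride traps 9 on oxygen and not on carbon.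

Step 5
Reactants: 6 2-geranyl-3-(methoxymethoxy)cyclobut-2-en-1-one; 10 triisopropyl[(5-methylhex-4-en-1-yn-1-yl)oxy]silane (1.5 equiv)
Product: 15 4-geranyl-5-(methoxymethoxy)-2-prenyl-3-(triisopropylsiloxy)phenol, via vinylketene 11 (not isolated), via vinylcyclobutenone 12 (not isolated), via dienylketene 13 (not isolated), via cyclohexadienone 14 (not isolated)
Conditions: toluene, 110 °C, sealed tube, argon
Reagents that add atoms: none
Why: Heating should open cyclobutenone 6 by 4π electrocyclic cleavage of its C1–C4 bond to vinylketene 11, whose central ketene carbon is attacked by the oxygen-remote, nucleophilic carbon of ynol ether 10 in a regiospecific [2+2] cycloaddition that gives vinylcyclobutenone 12. A second 4π opening gives dienylketene 13, which closes ring A by 6π electrocyclisation between the ketene carbon (C8a) and the terminal methylene (C4a), and cyclohexadienone 14 tautomerises to the phenol. The closest known reaction type is the Danheiser benzannulation of cyclobutenones with siloxyalkynes to resorcinol monosilyl ethers; here the cyclobutenone carries an alkoxy group on C3, so a higher temperature than usual is expected because the vinylogous ester is stabilised. No stereocentre survives, since the quaternary carbon of 12 is lost on ring opening. The selectivity needed is regiochemical and is secured by the polarisation of both partners: the ynol ether carbon away from oxygen bonds to the ketene carbonyl carbon, which puts prenyl beside the new hydroxyl (C8), the silyl ether on C7 and geranyl on C6 between the two protected oxygens. Isolated trisubstituted alkenes should not add to the ketene under these conditions, and the excess of 10 limits acylation of the product phenol by 11.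

Step 6
Reactants: 15 4-geranyl-5-(methoxymethoxy)-2-prenyl-3-(triisopropylsiloxy)phenol
Product: 16 THP ether of 15 at O1
Conditions: 3,4-dihydro-2H-pyran, pyridinium p-toluenesulfonate (PPTS, cat.), CH2Cl2, rt
Reagents that add atoms: 3,4-dihydro-2H-pyran, C1CCOC=C1
Why: Acid-catalysed addition of the phenol to the enol ether (tetrahydropyranylation) masks O1 as an acetal that directs lithiation, tolerates organolithium and basic peroxide, and is cleaved by far weaker acid than the MOM ether on O5, so that O1 and O5 stay distinguishable.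

Step 7
Reactants: 17 5-methoxyresorcinol
Product: 18 1-methoxy-3,5-bis(methoxymethoxy)benzene
Conditions: MOMCl, i-Pr2NEt, CH2Cl2, 0 °C → rt
Reagents that add atoms: chloromethyl methyl ether, COCCl
Why: Base-mediated O-alkylation of both phenols (Williamson-type) installs two MOM ethers that later direct metalation to the carbon between them and fall off in the final acid step.

Step 8
Reactants: 18 1-methoxy-3,5-bis(methoxymethoxy)benzene
Product: 20 4-methoxy-2,6-bis(methoxymethoxy)benzaldehyde, via aryllithium 19 (not isolated)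
Conditions: n-BuLi, TMEDA, THF, 0 °C; DMF, 0 °C → rt; H2O
Reagents that add atoms: N,N-dimethylformamide, CN(C)C=O
Why: Directed ortho-metalation takes place at the carbon flanked by both OMOM groups, which chelate lithium better than OMe, and aryllithium 19 is formylated by DMF.

Step 9
Reactants: 20 4-methoxy-2,6-bis(methoxymethoxy)benzaldehyde
Product: 21 (2E)-N-methoxy-3-[4-methoxy-2,6-bis(methoxymethoxy)phenyl]-N-methylprop-2-enamide
Conditions: (EtO)2P(O)CH2C(O)N(OMe)Me, NaH, THF, 0 °C → rt
Reagents that add atoms: diethyl {2-[methoxy(methyl)amino]-2-oxoethyl}phosphonate, CCOP(=O)(CC(=O)N(C)OC)OCC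
Why: Horner–Wadsworth–Emmons olefination with the amide-stabilised phosphonate anion should give the E alkene and installs the N-methoxy-N-methylamide needed for ketone formation.

Step 10
Reactants: 16 THP ether of 15 at O1; 21 (2E)-N-methoxy-3-[4-methoxy-2,6-bis(methoxymethoxy)phenyl]-N-methylprop-2-enamide
Product: 23 chalcone (2E)-1-[3-geranyl-2-(methoxymethoxy)-6-(oxan-2-yloxy)-5-prenyl-4-(triisopropylsiloxy)phenyl]-3-[4-methoxy-2,6-bis(methoxymethoxy)phenyl]prop-2-en-1-one, via aryllithium 22 (not isolated)
Conditions: n-BuLi, THF, 0 °C; 21, −78 → 0 °C; H2O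
Reagents that add atoms: none
Why: Directed ortho-metalation removes the only ring hydrogen, acidified by the flanking OTHP and OMOM groups, and aryllithium 22 adds once to the N-methoxy-N-methylamide (Weinreb ketone synthesis), the chelated adduct releasing the enone only on work-up, so that no hydroxide-mediated aldol step endangers the silyl ether.

Step 11
Reactants: 23 chalcone
Product: 24 (2R,3S)-epoxide of chalcone 23
Conditions: poly-L-leucine, urea–H2O2, DBU, THF, rt; filtration through basic alumina
Reagents that add atoms: urea–hydrogen peroxide, NC(N)=O.OO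
Why: Juliá–Colonna epoxidation: hydroperoxide adds to the enone held at the N-terminus of the poly-L-leucine helix, which exposes the alkene face that leads to the (2R,3S)-oxirane, and this nucleophilic oxidant leaves the electron-rich prenyl and geranyl alkenes untouched, so that the future C3 (R) is fixed here by the catalyst.

Step 12
Reactants: 24 (2R,3S)-epoxide of chalcone 23
Product: 26 (2R,3R)-6-geranyl-3-hydroxy-2-[4-methoxy-2,6-bis(methoxymethoxy)phenyl]-5-(methoxymethoxy)-8-prenyl-7-(triisopropylsiloxy)-2,3-dihydro-4H-chromen-4-one, via hydroxy epoxide 25 (not isolated)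
Conditions: PPTS, MeOH–CH2Cl2, rt
Reagents that add atoms: none
Why: Acetal exchange with methanol removes only the THP group, and the freed O1 hydroxyl opens the acid-activated oxirane at its aryl-bearing carbon (6-endo epoxide opening with inversion, S at that carbon becoming 2R while the other oxirane carbon becomes 3R unchanged), the 2,3-trans product also being the thermodynamic sink if a methanol adduct forms first and re-ionises, while O5 stays blocked and cannot compete.

Step 13
Reactants: 26 protected (2R,3R)-dihydroflavonol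
Product: 27 (2R,3R)-2-(2,6-dihydroxy-4-methoxyphenyl)-6-geranyl-3,5-dihydroxy-8-prenyl-7-(triisopropylsiloxy)-2,3-dihydro-4H-chromen-4-one
Conditions: 3 M aq. HCl–MeOH (1:5), rt → 40 °C
Reagents that add atoms: none
Why: Acid-catalysed acetal exchange with methanol cleaves the three MOM ethers, the one on O5 fastest because of the adjacent carbonyl, while the hindered silyl ether keeps O7 from adding to the flanking alkenes under acid.

Step 14
Reactants: 27 7-O-TIPS dihydroflavonol
Product: 28 (2R,3R)-2-(2,6-dihydroxy-4-methoxyphenyl)-6-geranyl-3,5,7-trihydroxy-8-prenyl-2,3-dihydro-4H-chromen-4-one (CNP0304077.2)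
Conditions: Bu4NF, AcOH, THF, 0 °C
Reagents that add atoms: none
Why: Fluoride cleaves the Si–O bond (desilylation) and acetic acid buffers the liberated phenoxide, so that the base-sensitive 2,3-trans-dihydroflavonol is neither epimerised nor oxidised.

Compound list
1 | 3-ethoxycyclobut-2-en-1-one | CCOC1=CC(=O)C1 | starting material
2 | cyclobutane-1,3-dione | O=C1CC(=O)C1 | intermediate
3 | geranyl bromide, (2E)-1-bromo-3,7-dimethylocta-2,6-diene | BrC/C=C(\C)CCC=C(C)C | starting material
4 | 3-(geranyloxy)cyclobut-2-en-1-one | O=C1C=C(OC/C=C(\C)CCC=C(C)C)C1 | intermediate, consumed in the flask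
5 | 2-geranyl-3-hydroxycyclobut-2-en-1-one | O=C1CC(O)=C1C/C=C(\C)CCC=C(C)C | intermediate
6 | 2-geranyl-3-(methoxymethoxy)cyclobut-2-en-1-one | O=C1CC(OCOC)=C1C/C=C(\C)CCC=C(C)C | intermediate
7 | ethyl 4-methylpent-3-enoate | CCOC(=O)CC=C(C)C | starting material
8 | lithium 1,1-dibromo-5-methylhexa-1,4-dien-2-olate | [Li+].[O-]C(=C(Br)Br)CC=C(C)C | intermediate, consumed in the flask
9 | lithium 5-methylhex-4-en-1-yn-1-olate | [Li+].[O-]C#CCC=C(C)C | intermediate, consumed in the flask
10 | triisopropyl[(5-methylhex-4-en-1-yn-1-yl)oxy]silane | CC(C)=CCC#CO[Si](C(C)C)(C(C)C)C(C)C | intermediate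
11 | 2-geranyl-3-(methoxymethoxy)buta-1,3-dien-1-one (vinylketene) | O=C=C(C/C=C(\C)CCC=C(C)C)C(=C)OCOC | intermediate, consumed in the flask
12 | 4-geranyl-4-[1-(methoxymethoxy)ethenyl]-2-prenyl-3-(triisopropylsiloxy)cyclobut-2-en-1-one (racemic) | O=C1C(CC=C(C)C)=C(O[Si](C(C)C)(C(C)C)C(C)C)C1(C/C=C(\C)CCC=C(C)C)C(=C)OCOC | intermediate, consumed in the flask
13 | (3E)-4-geranyl-5-(methoxymethoxy)-2-prenyl-3-(triisopropylsiloxy)hexa-1,3,5-trien-1-one (dienylketene, ketene carbon and vinyl group cis) | O=C=C(CC=C(C)C)/C(O[Si](C(C)C)(C(C)C)C(C)C)=C(/C/C=C(\C)CCC=C(C)C)C(=C)OCOC | intermediate, consumed in the flask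
14 | 4-geranyl-5-(methoxymethoxy)-2-prenyl-3-(triisopropylsiloxy)cyclohexa-2,4-dien-1-one | O=C1CC(OCOC)=C(C/C=C(\C)CCC=C(C)C)C(O[Si](C(C)C)(C(C)C)C(C)C)=C1CC=C(C)C | intermediate, consumed in the flask
15 | 4-geranyl-5-(methoxymethoxy)-2-prenyl-3-(triisopropylsiloxy)phenol | Oc1cc(OCOC)c(C/C=C(\C)CCC=C(C)C)c(O[Si](C(C)C)(C(C)C)C(C)C)c1CC=C(C)C | intermediate
16 | 2-[4-geranyl-5-(methoxymethoxy)-2-prenyl-3-(triisopropylsiloxy)phenoxy]oxane (racemic at the acetal carbon) | COCOc1cc(OC2CCCCO2)c(CC=C(C)C)c(O[Si](C(C)C)(C(C)C)C(C)C)c1C/C=C(\C)CCC=C(C)C | intermediate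
17 | 5-methoxyresorcinol (5-methoxybenzene-1,3-diol) | COc1cc(O)cc(O)c1 | starting material
18 | 1-methoxy-3,5-bis(methoxymethoxy)benzene | COCOc1cc(OC)cc(OCOC)c1 | intermediate
19 | [4-methoxy-2,6-bis(methoxymethoxy)phenyl]lithium | [Li]c1c(OCOC)cc(OC)cc1OCOC | intermediate, consumed in the flask
20 | 4-methoxy-2,6-bis(methoxymethoxy)benzaldehyde | COCOc1cc(OC)cc(OCOC)c1C=O | intermediate
21 | (2E)-N-methoxy-3-[4-methoxy-2,6-bis(methoxymethoxy)phenyl]-N-methylprop-2-enamide | CON(C)C(=O)/C=C/c1c(OCOC)cc(OC)cc1OCOC | intermediate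
22 | [3-geranyl-2-(methoxymethoxy)-6-(oxan-2-yloxy)-5-prenyl-4-(triisopropylsiloxy)phenyl]lithium | [Li]c1c(OCOC)c(C/C=C(\C)CCC=C(C)C)c(O[Si](C(C)C)(C(C)C)C(C)C)c(CC=C(C)C)c1OC1CCCCO1 | intermediate, consumed in the flask
23 | (2E)-1-[3-geranyl-2-(methoxymethoxy)-6-(oxan-2-yloxy)-5-prenyl-4-(triisopropylsiloxy)phenyl]-3-[4-methoxy-2,6-bis(methoxymethoxy)phenyl]prop-2-en-1-one | COCOc1c(C/C=C(\C)CCC=C(C)C)c(O[Si](C(C)C)(C(C)C)C(C)C)c(CC=C(C)C)c(OC2CCCCO2)c1C(=O)/C=C/c1c(OCOC)cc(OC)cc1OCOC | intermediate
24 | [3-geranyl-2-(methoxymethoxy)-6-(oxan-2-yloxy)-5-prenyl-4-(triisopropylsiloxy)phenyl]{(2R,3S)-3-[4-methoxy-2,6-bis(methoxymethoxy)phenyl]oxiran-2-yl}methanone | COCOc1c(C/C=C(\C)CCC=C(C)C)c(O[Si](C(C)C)(C(C)C)C(C)C)c(CC=C(C)C)c(OC2CCCCO2)c1C(=O)[C@@H]1O[C@H]1c1c(OCOC)cc(OC)cc1OCOC | intermediate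
25 | [3-geranyl-6-hydroxy-2-(methoxymethoxy)-5-prenyl-4-(triisopropylsiloxy)phenyl]{(2R,3S)-3-[4-methoxy-2,6-bis(methoxymethoxy)phenyl]oxiran-2-yl}methanone | COCOc1c(C/C=C(\C)CCC=C(C)C)c(O[Si](C(C)C)(C(C)C)C(C)C)c(CC=C(C)C)c(O)c1C(=O)[C@@H]1O[C@H]1c1c(OCOC)cc(OC)cc1OCOC | intermediate, consumed in the flask
26 | (2R,3R)-6-geranyl-3-hydroxy-2-[4-methoxy-2,6-bis(methoxymethoxy)phenyl]-5-(methoxymethoxy)-8-prenyl-7-(triisopropylsiloxy)-2,3-dihydro-4H-chromen-4-one | COc1cc(OCOC)c([C@H]2Oc3c(CC=C(C)C)c(O[Si](C(C)C)(C(C)C)C(C)C)c(C/C=C(\C)CCC=C(C)C)c(OCOC)c3C(=O)[C@@H]2O)c(OCOC)c1 | intermediate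
27 | (2R,3R)-2-(2,6-dihydroxy-4-methoxyphenyl)-6-geranyl-3,5-dihydroxy-8-prenyl-7-(triisopropylsiloxy)-2,3-dihydro-4H-chromen-4-one | COc1cc(O)c([C@H]2Oc3c(CC=C(C)C)c(O[Si](C(C)C)(C(C)C)C(C)C)c(C/C=C(\C)CCC=C(C)C)c(O)c3C(=O)[C@@H]2O)c(O)c1 | intermediate
28 | (2R,3R)-2-(2,6-dihydroxy-4-methoxyphenyl)-6-[(2E)-3,7-dimethylocta-2,6-dien-1-yl]-3,5,7-trihydroxy-8-(3-methylbut-2-en-1-yl)-2,3-dihydro-4H-chromen-4-one | COc1cc(O)c([C@H]2Oc3c(CC=C(C)C)c(O)c(C/C=C(\C)CCC=C(C)C)c(O)c3C(=O)[C@@H]2O)c(O)c1 | target

Total step count: 14. Longest linear sequence: 10 steps (1, 2, 3, 5, 6, 10, 11, 12, 13, 14).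

Steps most likely to fail

Step 5. The ring opening of the donor-stabilised cyclobutenone may need a temperature at which the siloxyalkyne rearranges by silyl shift to a silylketene or the MOM enol ether is lost, and the phenol formed may be acylated by unreacted vinylketene. The fallback generates the same vinylketene 11 at or below room temperature by 1,4-dehydrochlorination instead of ring opening. It sets out from geranyl bromide 3 and siloxyalkyne 10 and comes back at phenol 15. Methyl acetoacetate is C-alkylated with 3 (NaH, THF) to methyl (4E)-2-acetyl-5,9-dimethyldeca-4,8-dienoate F1. Its sodium enolate is O-alkylated with MOMCl (NaH, THF–DMPU) to methyl 2-geranyl-3-(methoxymethoxy)but-2-enoate F2. KOSiMe3 in THF should give potassium 2-geranyl-3-(methoxymethoxy)but-2-enoate F3, and oxalyl chloride (CH2Cl2, 0 °C) 2-geranyl-3-(methoxymethoxy)but-2-enoyl chloride F4. Slow addition of Et3N to F4 and 10 in toluene removes a γ-hydrogen and chloride to give 11, which 10 traps. Brief warming to 80 °C should then take 12 through 13 and 14 to 15.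

Step 11. The enone lies between two di-ortho-substituted, electron-rich aryl groups, so binding to the peptide helix and hydroperoxide addition may be slow and the facial selectivity poor; the very electron-rich benzylic oxirane may also open during handling. The fallback replaces asymmetric catalysis by racemic synthesis and resolution. It sets out from chalcone 23 and comes back at 26. Weitz–Scheffer epoxidation with t-BuOOH and DBU in toluene should give the trans-epoxide as a racemate at the oxirane, that is 24 together with the (2S,3R)-epoxide of chalcone 23 F5. The conditions of step 12 convert both series, the mirror-image one passing through the (2S,3R)-hydroxy epoxide F6, into racemic 2,3-trans product, that is 26 and the (2S,3S)-enantiomer of 26 F7 (a true racemate, since the THP carbon is gone). Chromatography on a chiral stationary phase (amylose tris(3,5-dimethylphenylcarbamate)) separates 26 from F7.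

Step 2. Mono-selectivity may be lost (C,O- and C,C-dialkylation), the E geometry of the allyl unit may erode during ionisation, and dione 2 may decompose before it reacts. The fallback places the chain on the ring carbon by building the four-membered ring around it. It sets out from geranyl bromide 3 and comes back at enol 5. The lithium enolate of ethyl acetate (LiN(i-Pr)2, THF, −78 °C) is alkylated with 3 to ethyl (4E)-5,9-dimethyldeca-4,8-dienoate F8. LiOH gives (4E)-5,9-dimethyldeca-4,8-dienoic acid F9, and oxalyl chloride gives (4E)-5,9-dimethyldeca-4,8-dienoyl chloride F10. Et3N generates (4E)-5,9-dimethyldeca-1,4,8-trien-1-one F11 (geranylketene) in the presence of ethoxyacetylene, and the [2+2] cycloaddition should give 3-ethoxy-4-geranylcyclobut-2-en-1-one F12. Hydrolysis with 2 M aq. HCl, as in step 1, gives 2-geranylcyclobutane-1,3-dione, whose enol is 5.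

Further compounds
F1 | step 5 | methyl (4E)-2-acetyl-5,9-dimethyldeca-4,8-dienoate (racemic) | COC(=O)C(C(C)=O)C/C=C(\C)CCC=C(C)C
F2 | step 5 | methyl 2-geranyl-3-(methoxymethoxy)but-2-enoate (enol ether geometry not controlled) | COC(=O)C(C/C=C(\C)CCC=C(C)C)=C(C)OCOC
F3 | step 5 | potassium 2-geranyl-3-(methoxymethoxy)but-2-enoate | [K+].[O-]C(=O)C(C/C=C(\C)CCC=C(C)C)=C(C)OCOC
F4 | step 5 | 2-geranyl-3-(methoxymethoxy)but-2-enoyl chloride | ClC(=O)C(C/C=C(\C)CCC=C(C)C)=C(C)OCOC
F5 | step 11 | (2S,3R)-epoxide of chalcone 23 (mirror image of 24 at the oxirane) | COCOc1c(C/C=C(\C)CCC=C(C)C)c(O[Si](C(C)C)(C(C)C)C(C)C)c(CC=C(C)C)c(OC2CCCCO2)c1C(=O)[C@H]1O[C@@H]1c1c(OCOC)cc(OC)cc1OCOC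
F6 | step 11 | (2S,3R)-hydroxy epoxide (enantiomer of 25) | COCOc1c(C/C=C(\C)CCC=C(C)C)c(O[Si](C(C)C)(C(C)C)C(C)C)c(CC=C(C)C)c(O)c1C(=O)[C@H]1O[C@@H]1c1c(OCOC)cc(OC)cc1OCOC
F7 | step 11 | (2S,3S)-enantiomer of 26 | COc1cc(OCOC)c([C@@H]2Oc3c(CC=C(C)C)c(O[Si](C(C)C)(C(C)C)C(C)C)c(C/C=C(\C)CCC=C(C)C)c(OCOC)c3C(=O)[C@H]2O)c(OCOC)c1
F8 | step 2 | ethyl (4E)-5,9-dimethyldeca-4,8-dienoate | CCOC(=O)CC/C=C(\C)CCC=C(C)C
F9 | step 2 | (4E)-5,9-dimethyldeca-4,8-dienoic acid | OC(=O)CC/C=C(\C)CCC=C(C)C
F10 | step 2 | (4E)-5,9-dimethyldeca-4,8-dienoyl chloride | ClC(=O)CC/C=C(\C)CCC=C(C)C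
F11 | step 2 | (4E)-5,9-dimethyldeca-1,4,8-trien-1-one (geranylketene, consumed in the flask) | O=C=CC/C=C(\C)CCC=C(C)C
F12 | step 2 | 3-ethoxy-4-geranylcyclobut-2-en-1-one (racemic) | CCOC1=CC(=O)C1C/C=C(\C)CCC=C(C)C
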